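**Retrosynthetic overview**
- The oxirane is made last, by Shi epoxidation of the C10=C11 olefin; that olefin comes from an allyl group by cross-metathesis, and both angelates from one double acylation of the C5/C8 diol.
- Key C8–C9 disconnection: reagent-controlled allylboration of an α-methylene aldehyde (ring fragment, C1–C8) with an allyl fragment, which sets C8.
- The enal comes from the isopropenyl group of the fully substituted ring (ene chlorination, acetate, alcohol, aldehyde).
- Ring stereocentres come from (S)-carvone: α'-hydroxylation, Luche reduction, hydroxyl-directed epoxidation, trans-diaxial opening by chloride; C6 is then inverted by oxidation/reduction.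
- Rings: the cyclohexane is taken from carvone and never formed; a ring epoxide (opened) and a dioxolane (protecting group) are temporary; the only ring built for the target, the oxirane, is closed in the final step.

Locants used in all names: ring C1 (bears the side chain) to C6 as in the target (C3 = CHCl, C4 = C(CH3)O, C5 and C6 oxygenated); side chain C7 (=CH2) to C11; β = the ring face carrying the C1 side chain, α = the opposite face. TBS = tert-butyldimethylsilyl; Ipc = isopinocampheyl.

**Step 1**
Reactants: 1 (S)-(+)-carvone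
Product: 3 6α-hydroxycarvone (OH trans to the isopropenyl group), via silyl dienol ether 2 (not isolated)
Conditions: LiN(iPr)2, THF, −78 °C; Me3SiCl; then mCPBA, hexane, −15 °C; then 1 M HCl, THF, rt
Reagents that add atoms: mCPBA, O=C(OO)c1cccc(Cl)c1
Why: Rubottom oxidation: kinetic deprotonation at the only α'-position (C6) and epoxidation of the electron-rich silyl enol ether anti to the neighbouring isopropenyl group give the trans ketol; this centre is reset in steps 8–9, so its ratio is not critical.

**Step 2**
Reactants: 3 6α-hydroxycarvone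
Product: 4 6α-TBS ether
Conditions: TBSCl, imidazole, DMF, rt
Reagents that add atoms: tert-butyldimethylsilyl chloride, CC(C)(C)[Si](C)(C)Cl
Why: Standard silylation of a secondary alcohol; it keeps the C6 oxygen inert and non-directing through steps 3–6.

**Step 3**
Reactants: 4 6α-TBS ether
Product: 5 5β-allylic alcohol
Conditions: NaBH4, CeCl3·7H2O, MeOH, −78 → −40 °C
Reagents that add atoms: none
Why: Luche 1,2-reduction: axial hydride delivery gives the equatorial 5β-alcohol, cis to the C1 substituent as in carvone → cis-carveol and trans to the equatorial 6α-silyloxy group.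

**Step 4**
Reactants: 5 5β-allylic alcohol
Product: 6 3β,4β-epoxy alcohol
Conditions: VO(acac)2 (2 mol%), t-BuOOH, CH2Cl2, 0 °C → rt
Reagents that add atoms: tert-butyl hydroperoxide, CC(C)(C)OO
Why: Hydroxyl-directed vanadium-catalysed epoxidation delivers oxygen syn to the 5β-OH (sets C4) and leaves the isolated isopropenyl olefin alone.

**Step 5**
Reactants: 6 3β,4β-epoxy alcohol
Product: 7 3α-chloro-4β,5β-diol
Conditions: LiCl, AcOH, THF, rt
Reagents that add atoms: lithium chloride, [Li+].[Cl-]
Why: Trans-diaxial (Fürst–Plattner) epoxide opening: in the half-chair with both C1 and C6 substituents equatorial, chloride attacks the secondary C3 with inversion, giving axial 3α-Cl and axial 4β-OH.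

**Step 6**
Reactants: 7 3α-chloro-4β,5β-diol
Product: 8 4β,5β-acetonide
Conditions: 2-methoxypropene, PPTS (cat.), CH2Cl2, 0 °C → rt
Reagents that add atoms: 2-methoxypropene, COC(C)=C
Why: Ketalisation of the cis diol masks the C5 hydroxyl for the C6 oxidation and the tertiary hydroxyl so that later bases cannot reclose the chlorohydrin.

**Step 7**
Reactants: 8 4β,5β-acetonide
Product: 9 6α-alcohol
Conditions: Bu4NF, THF, 0 °C → rt
Reagents that add atoms: none
Why: Fluoride desilylation; the 6α-oxygen is cis to the C3 chloride, so no transannular displacement is possible.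

**Step 8**
Reactants: 9 6α-alcohol
Product: 10 6-ketone
Conditions: Dess–Martin periodinane, CH2Cl2, rt
Reagents that add atoms: none
Why: Dess–Martin oxidation under non-basic conditions leaves the epimerisable C1 and C5 centres untouched.

**Step 9**
Reactants: 10 6-ketone
Product: 11 6β-alcohol
Conditions: LiBH(s-Bu)3, THF, −78 °C; then H2O
Reagents that add atoms: none
Why: Bulky-hydride reduction: the β-face is screened by the axial C4–O bond of the cis-fused dioxolane, so hydride enters equatorially from the α-face and gives the axial 6β-alcohol, cis to the C1 and C5 substituents.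

**Step 10**
Reactants: 11 6β-alcohol
Product: 12 6β-TBS ether
Conditions: TBSOTf, 2,6-lutidine, CH2Cl2, −78 → 0 °C
Reagents that add atoms: tert-butyldimethylsilyl triflate, CC(C)(C)[Si](C)(C)OS(=O)(=O)C(F)(F)F
Why: Triflate-mediated silylation of the hindered axial alcohol without forming an alkoxide, which could displace the trans-1,4 chloride.

**Step 11**
Reactants: 12 6β-TBS ether
Product: 13 allylic chloride (C7(=CH2)–CH2Cl)
Conditions: Ca(OCl)2, CO2 (solid), CH2Cl2/H2O, 0 °C
Reagents that add atoms: calcium hypochlorite, [Ca+2].[O-]Cl.[O-]Cl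
Why: Ene-type allylic chlorination by HOCl: chlorine adds to the terminal CH2 of the only olefin and a methyl proton is lost, giving the 2-substituted allyl chloride.

**Step 12**
Reactants: 13 allylic chloride
Product: 14 allylic acetate
Conditions: KOAc, Bu4NI (cat.), DMF, 50 °C
Reagents that add atoms: potassium acetate, [K+].CC(=O)[O-]
Why: SN2 displacement of the primary allylic chloride with iodide catalysis; the axial secondary C3 chloride next to a quaternary carbon is inert.

**Step 13**
Reactants: 14 allylic acetate
Product: 15 allylic alcohol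
Conditions: K2CO3 (cat.), MeOH, 0 °C → rt
Reagents that add atoms: none
Why: Base-catalysed transesterification; the masked tertiary oxygen prevents epoxide formation from the chlorohydrin.

**Step 14**
Reactants: 15 allylic alcohol
Product: 16 enal (2-substituted acrolein)
Conditions: activated MnO2, CH2Cl2, rt; used at once
Reagents that add atoms: none
Why: MnO2 oxidation is selective for the allylic alcohol and neutral, so the α-methylene aldehyde does not isomerise into conjugation with the ring.

**Step 15**
Reactants: 16 enal, 17 allylmagnesium bromide CH2=CHCH2MgBr, 18 (−)-B-methoxydiisopinocampheylborane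
Product: 21 (8S)-homoallylic alcohol, via B-allyldiisopinocampheylborane 19 (not isolated), via diisopinocampheylborinate 20 (not isolated)
Conditions: 18, 17, Et2O, −78 °C → rt; 16, Et2O, −78 °C; then NaOH, 30% H2O2, 0 °C → rt
Reagents that add atoms: none
Why: Brown asymmetric allylboration (carbonyl allylation): the (−)-Ipc2B-allyl reagent attacks the Si face of the aldehyde through a chair six-membered transition state and forms the C8–C9 bond with 8S configuration under reagent control; the minor epimer is removed by chromatography.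

**Step 16**
Reactants: 21 (8S)-homoallylic alcohol
Product: 22 4β,5β,8-triol
Conditions: AcOH/H2O 4:1, 45 °C
Reagents that add atoms: none
Why: Acid hydrolysis of the acetonide, done before any trisubstituted olefin or epoxide is present; the hindered axial secondary TBS ether survives aqueous acetic acid.

**Step 17**
Reactants: 23 angelic acid
Product: 24 angelic 2,4,6-trichlorobenzoic anhydride
Conditions: 2,4,6-trichlorobenzoyl chloride, Et3N, toluene, rt; filter
Reagents that add atoms: 2,4,6-trichlorobenzoyl chloride, O=C(Cl)c1c(Cl)cc(Cl)cc1Cl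
Why: Yamaguchi-type mixed anhydride formation activates the acid without touching the Z olefin.

**Step 18**
Reactants: 22 4β,5β,8-triol, 24 angelic 2,4,6-trichlorobenzoic anhydride
Product: 25 5,8-bis-angelate
Conditions: 24 (excess), toluene, 80 °C, no DMAP
Reagents that add atoms: none
Why: Acylation by the mixed anhydride at its less hindered angeloyl carbonyl, without a nucleophilic catalyst, so Z → E isomerisation to the tiglate is avoided; the two secondary alcohols react and the tertiary C4-OH does not.

**Step 19**
Reactants: 25 5,8-bis-angelate, 26 2-methyl-2-butene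
Product: 27 prenyl bis-angelate (C10=C11)
Conditions: second-generation Grubbs catalyst RuCl2(=CHPh)(PCy3)(H2IMes) (5 mol%), 26 (large excess)/CH2Cl2, 35 °C
Reagents that add atoms: none
Why: Olefin cross-metathesis converts the terminal vinyl group into the isopropylidene; the hindered 1,1-disubstituted olefin and the conjugated angelates are inert, and the excess of 26 outruns ring closure onto the angelate.

**Step 20**
Reactants: 27 prenyl bis-angelate
Product: 28 4β,6β-diol
Conditions: HF·pyridine, pyridine, THF, 0 °C → rt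
Reagents that add atoms: none
Why: Fluoride desilylation under mildly acidic conditions, so there is no base to close the chlorohydrin or move the C5 angelate to C6.

**Step 21**
Reactants: 28 4β,6β-diol
Product: 29 CNP0158207.1 (target)
Conditions: D-fructose-derived Shi ketone (1 equiv in portions), Oxone (2KHSO5·KHSO4·K2SO4), NaHCO3, Bu4NHSO4 (cat.), MeCN–(MeO)2CH2/aq. Na2EDTA, 0 °C, pH 7.5–8
Reagents that add atoms: potassium peroxymonosulfate KHSO5, [K+].[O-]S(=O)(=O)OO
Why: Shi asymmetric epoxidation: the chiral dioxirane attacks the electron-rich trisubstituted C10=C11 olefin through a spiro transition state to give the 10R epoxide, while the 1,1-disubstituted and conjugated olefins are too slow and pH 8 keeps the chlorohydrin and esters intact.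

**Compound list**
1 | (S)-(+)-carvone; (5S)-2-methyl-5-(prop-1-en-2-yl)cyclohex-2-en-1-one | CC(=C)[C@H]1CC=C(C)C(=O)C1 | starting material
2 | silyl dienol ether of 1 (C5–OSiMe3, C3=C4 and C5=C6 double bonds; not isolated) | CC(=C)[C@H]1CC=C(C)C(O[Si](C)(C)C)=C1 | intermediate
3 | 6α-hydroxycarvone; (5R,6R)-6-hydroxy-2-methyl-5-(prop-1-en-2-yl)cyclohex-2-en-1-one | CC(=C)[C@H]1CC=C(C)C(=O)[C@@H]1O | intermediate
4 | 6α-TBS ether of 3 | CC(=C)[C@H]1CC=C(C)C(=O)[C@@H]1O[Si](C)(C)C(C)(C)C | intermediate
5 | 5β-hydroxy-6α-(TBS-oxy)-4-methyl-1β-isopropenylcyclohex-3-ene | CC(=C)[C@H]1CC=C(C)[C@@H](O)[C@@H]1O[Si](C)(C)C(C)(C)C | intermediate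
6 | 3β,4β-epoxy-5β-hydroxy-6α-(TBS-oxy) compound | CC(=C)[C@H]1C[C@H]2O[C@@]2(C)[C@@H](O)[C@@H]1O[Si](C)(C)C(C)(C)C | intermediate
7 | 3α-chloro-4β,5β-dihydroxy-4α-methyl-6α-(TBS-oxy)-1β-isopropenylcyclohexane | CC(=C)[C@H]1C[C@H](Cl)[C@@](C)(O)[C@@H](O)[C@@H]1O[Si](C)(C)C(C)(C)C | intermediate
8 | 4β,5β-O-isopropylidene derivative of 7 | CC(=C)[C@H]1C[C@H](Cl)[C@@]2(C)OC(C)(C)O[C@H]2[C@@H]1O[Si](C)(C)C(C)(C)C | intermediate
9 | 6α-alcohol (acetonide) | CC(=C)[C@H]1C[C@H](Cl)[C@@]2(C)OC(C)(C)O[C@H]2[C@@H]1O | intermediate
10 | 6-ketone (acetonide) | CC(=C)[C@H]1C[C@H](Cl)[C@@]2(C)OC(C)(C)O[C@H]2C1=O | intermediate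
11 | 6β-alcohol (acetonide) | CC(=C)[C@H]1C[C@H](Cl)[C@@]2(C)OC(C)(C)O[C@H]2[C@H]1O | intermediate
12 | 6β-TBS ether (acetonide) | CC(=C)[C@H]1C[C@H](Cl)[C@@]2(C)OC(C)(C)O[C@H]2[C@H]1O[Si](C)(C)C(C)(C)C | intermediate
13 | 8-chloride; 1β-(3-chloroprop-1-en-2-yl) compound | C=C(CCl)[C@H]1C[C@H](Cl)[C@@]2(C)OC(C)(C)O[C@H]2[C@H]1O[Si](C)(C)C(C)(C)C | intermediate
14 | 8-acetate | C=C(COC(C)=O)[C@H]1C[C@H](Cl)[C@@]2(C)OC(C)(C)O[C@H]2[C@H]1O[Si](C)(C)C(C)(C)C | intermediate
15 | 8-alcohol | C=C(CO)[C@H]1C[C@H](Cl)[C@@]2(C)OC(C)(C)O[C@H]2[C@H]1O[Si](C)(C)C(C)(C)C | intermediate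
16 | 8-aldehyde; 2-substituted acrolein | C=C(C=O)[C@H]1C[C@H](Cl)[C@@]2(C)OC(C)(C)O[C@H]2[C@H]1O[Si](C)(C)C(C)(C)C | intermediate
17 | allylmagnesium bromide | C=CC[Mg]Br | starting material
18 | (−)-B-methoxydiisopinocampheylborane, from (+)-α-pinene | COB([C@@H]1C[C@@H]2C[C@H]([C@H]1C)C2(C)C)[C@@H]1C[C@@H]2C[C@H]([C@H]1C)C2(C)C | starting material
19 | (−)-B-allyldiisopinocampheylborane (not isolated) | C=CCB([C@@H]1C[C@@H]2C[C@H]([C@H]1C)C2(C)C)[C@@H]1C[C@@H]2C[C@H]([C@H]1C)C2(C)C | intermediate
20 | diisopinocampheylborinate of 21 (not isolated) | C=C([C@H](CC=C)OB([C@@H]3C[C@@H]4C[C@H]([C@H]3C)C4(C)C)[C@@H]3C[C@@H]4C[C@H]([C@H]3C)C4(C)C)[C@H]1C[C@H](Cl)[C@@]2(C)OC(C)(C)O[C@H]2[C@H]1O[Si](C)(C)C(C)(C)C | intermediate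
21 | (8S)-homoallylic alcohol; acetonide and 6β-TBS ether | C=C([C@H](CC=C)O)[C@H]1C[C@H](Cl)[C@@]2(C)OC(C)(C)O[C@H]2[C@H]1O[Si](C)(C)C(C)(C)C | intermediate
22 | (8S)-3α-chloro-4β,5β,8-triol; 6β-TBS ether | C=C([C@H](CC=C)O)[C@H]1C[C@H](Cl)[C@@](C)(O)[C@@H](O)[C@H]1O[Si](C)(C)C(C)(C)C | intermediate
23 | angelic acid; (Z)-2-methylbut-2-enoic acid | C/C=C(/C)C(=O)O | starting material
24 | angelic 2,4,6-trichlorobenzoic anhydride | C/C=C(/C)C(=O)OC(=O)c1c(Cl)cc(Cl)cc1Cl | intermediate
25 | 5β,8-bis-angelate with terminal vinyl group; 6β-TBS ether | C=C([C@H](CC=C)OC(=O)/C(C)=C\C)[C@H]1C[C@H](Cl)[C@@](C)(O)[C@@H](OC(=O)/C(C)=C\C)[C@H]1O[Si](C)(C)C(C)(C)C | intermediate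
26 | 2-methyl-2-butene | CC=C(C)C | starting material
27 | 5β,8-bis-angelate with C10=C11 prenyl olefin; 6β-TBS ether | C=C([C@H](CC=C(C)C)OC(=O)/C(C)=C\C)[C@H]1C[C@H](Cl)[C@@](C)(O)[C@@H](OC(=O)/C(C)=C\C)[C@H]1O[Si](C)(C)C(C)(C)C | intermediate
28 | desilylated 4β,6β-diol bis-angelate (C10=C11 olefin) | C=C([C@H](CC=C(C)C)OC(=O)/C(C)=C\C)[C@H]1C[C@H](Cl)[C@@](C)(O)[C@@H](OC(=O)/C(C)=C\C)[C@H]1O | intermediate
29 | CNP0158207.1; (1R,3S,4S,5S,6S,8S,10R)-3-chloro-4,6-dihydroxy-10,11-epoxy-5,8-bis(angeloyloxy) compound | C=C([C@H](C[C@H]1OC1(C)C)OC(=O)/C(C)=C\C)[C@H]1C[C@H](Cl)[C@@](C)(O)[C@@H](OC(=O)/C(C)=C\C)[C@H]1O | target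

**Totals**
Total step count: 21. Longest linear sequence: 20 steps from 1 (steps 1–16 and 18–21); step 17 is a one-step side branch.

**Steps most likely to fail, with fallbacks**

Step 11 (allylic chlorination of the hindered isopropenyl group: wrong proton loss or over-chlorination). The fallback sets out from 12 and oxidises the isopropenyl methyl directly with SeO2 (cat.) and t-BuOOH in CH2Cl2 at rt (ene reaction, then 2,3-sigmatropic shift). This gives a mixture of allylic alcohol 15 and enal 16; it rejoins the route at 15, and the MnO2 treatment of step 14 converges the mixture to 16. No compound outside the list is made (F0).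

Step 18 (double angeloylation, with the C5 hydroxyl flanked by a quaternary carbon and the axial silyl ether; risk of incomplete acylation or tiglate formation). The fallback sets out from 22 and builds the Z olefins after acylation. Both secondary alcohols are esterified with 2-[bis(2,2,2-trifluoroethoxy)phosphoryl]propanoic acid (EDC·HCl, DMAP, CH2Cl2); DMAP can be used here because no isomerisable olefin is present yet. This gives the bis(phosphonopropanoate) F1. Still–Gennari olefination of F1 (KN(SiMe3)2, 2 equiv, 18-crown-6, THF, −78 °C, then acetaldehyde) forms both (Z)-2-methylbut-2-enoates and comes back to the route at 25. The phosphonates are far more acidic than the tertiary alcohol, so exactly two equivalents of base at −78 °C should leave the chlorohydrin closed-ring-free.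

Step 21 (last-step Shi epoxidation on a substrate with free hydroxyls, a chlorohydrin and two esters; risk of alcohol oxidation, poor solubility or a hard final separation of C10 epimers). The fallback sets out from 27 and changes the order of events. The same Shi epoxidation is run while C6 is still silylated, giving the silyl-protected epoxide F2, which is lipophilic and easier to purify from its C10 epimer. F2 is then desilylated with HF·pyridine buffered by excess pyridine in THF at 0 °C, conditions a trisubstituted epoxide tolerates, and the route is rejoined at 29.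

**Further compounds**
F0 | step 11 | none | none
F1 | step 18 | 5β,8-bis{2-[bis(2,2,2-trifluoroethoxy)phosphoryl]propanoate} of 22 (6β-TBS ether; epimers at the phosphonate carbons) | C=C([C@H](CC=C)OC(=O)C(C)P(=O)(OCC(F)(F)F)OCC(F)(F)F)[C@H]1C[C@H](Cl)[C@@](C)(O)[C@@H](OC(=O)C(C)P(=O)(OCC(F)(F)F)OCC(F)(F)F)[C@H]1O[Si](C)(C)C(C)(C)C
F2 | step 21 | (10R)-10,11-epoxide of 27 (6β-TBS ether of the target) | C=C([C@H](C[C@H]1OC1(C)C)OC(=O)/C(C)=C\C)[C@H]1C[C@H](Cl)[C@@](C)(O)[C@@H](OC(=O)/C(C)=C\C)[C@H]1O[Si](C)(C)C(C)(C)C
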